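The earlier runs and the new flask are simulated with constants of no real substance; scatter was added.

Count the feed.

| setting | south-east | north-west | flask |
|---|---|---|---|
| starting material | 0.063 M (fed, over 10 min) | 0.13 M (fed, over 10 min) | 0.063 M (fed, over 10 min) |
| partner | 0.189 M | 0.189 M | 0.189 M |
| remark | the very flask that is asked about, followed so far | run made earlier |  |
| time |  |  | 10 min |

- south-east (time / min: starting material / %, mono adduct / %, bis adduct / %): 0.417: 4.7, 0, 0; 0.833: 9.5, 0, 0; 1.33: 11.5, 1.9, 0.2; 2.50: 20.0, 2.7, 2.5; 5.00: 35.0, 13.7, 2.1
- north-west (time / min: starting material / %, mono adduct / %, bis adduct / %): 1.33: 11.5, 1.4, 0; 3.00: 24.4, 5.8, 1.3; 4.00: 29.2, 8.9, 0.2; 6.00: 41.2, 19.1, 1.3; 8.00: 47.6, 27.8, 0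

(standard deviation of a reading: 1 percentage point)

- percentages count the whole charge, also what has not yet gone in

- the starting material standing at 10 min, as a percentage of the starting material charged
- the mono adduct standing at 10 min, as a percentage of the starting material charged
- the bis adduct standing at 10 min, as a percentage of the starting material charged
- the tris adduct standing at 10 min, as a percentage of the starting material charged

The feed adds a steady share of the charge each minute, and standing starting material is what conversion has not taken. In the south-east run, the converted share at 5.00 min is fed minus standing, and two trapezoids give the area under the standing curve: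

clearance = converted share / area = 0.160 min⁻¹

This clearance, the share of standing starting material converted per minute, is a pseudo-first-order constant and a reading with scatter. The north-west run, with twice the charge, reads 0.153 min⁻¹, so the order in starting material reads as 1. Both runs start from one partner charge, so first order in partner is assumed here. For a constant clearance in this flask:

standing = (feed rate / clearance) × (1 − exp(−clearance × time))

Bound from below, the read clearance undiminished: 49.9%.

Partner left, at one per conversion and with later steps not counted: 83.3%.

Bound from above, clearance at that partner: 0.133 min⁻¹ gives 55.2%.

Partner curve replaced by its mean, 91.6%: 0.147 min⁻¹ gives 52.5%, with a possible error of 2.7 percentage points.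

The forecast, which calls the step “first order in starting material”, gives 52% of starting material, 44% of mono adduct, 3.7% of bis adduct and 0.2% of tris adduct, its starting material lying above 49.9% and below 55.2%.

The flask gives 53.1% of starting material, 37.9% of mono adduct, 0.767% of bis adduct and 0.393% of tris adduct. Its starting material stands 0.60 points above the mean reckoning and inside the bracket.

    starting material + partner → mono adduct + by-product (k = 0.0140 L mol⁻¹ s⁻¹)
    partner + mono adduct → bis adduct + by-product (k = 7.60 × 10⁻⁴ L mol⁻¹ s⁻¹)
    partner + bis adduct ⇌ tris adduct + by-product (K = 14.0, k = 0.0160 L mol⁻¹ s⁻¹)
    bis adduct + by-product → side product (k = 0.0100 L mol⁻¹ s⁻¹)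
    mono adduct → decomposed reagent (k = 8.40 × 10⁻⁴ s⁻¹)

The same reckoning serves a neighbouring flask charged with 0.16 M of starting material, other settings as in this flask. Its lower bound stays 49.9%. Its partner left, reckoned the same way, is 57.6%, which gives an upper bound of 65.3%. Its mean partner, 78.8%, gives 56.8%. The neighbouring flask holds 57.6% of starting material at 10.0 min, with 63% of its partner left.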